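**Plan**

- The target is an achiral depside, so no stereochemistry has to be set. Ring A is the benzoate ring, numbered as in its name: C1 (ester), C2 and C4 (hydroxyl), C3 and C5 (formyl), C6 (methyl). Ring B is the fully substituted chloro-methoxy-trimethylphenyl group.
- Retrosynthetic cuts, in order: the two O–alkyl bonds and the two C–CHO bonds on ring A; then the ring A bonds C5–C6 and C3–C4; then the pyrone O1–C2 and C4–C5 bonds; last the aryl ester C–O bond.
- Enabling feature: ring A C1, C6, C2 and C3 are C5, C6, C4 and C3 of a 4-alkoxy-6-methyl-2-pyrone-5-carboxylate, whose O1 and lactone carbonyl C2 leave as CO2. Oxygenated ring A C4 lies para to the ester, which is where a 1,1-dialkoxyethene places its acetal carbon; ring A C5 is its CH2 carbon.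
- Forward: the ring B phenol is made from 2,4,5-trimethylphenol, acylated by acetylketene (the hindered ester bond is made on an open chain), annulated to the 2-pyrone and O-methylated. The pyrone ring is then turned into benzene ring A by cycloaddition with 1,1-diethoxyethene and loss of CO2 and ethanol.
- Double formylation and chelation-controlled removal of the two ring A alkyl groups complete the route.

Key step: step 8

**Route**

Step 1
Reactants: 1 2,4,5-trimethylphenol
Product: 2 2-chloro-3,4,6-trimethylphenol
Conditions: SO2Cl2 (1.05 equiv), CH2Cl2, 0 °C to rt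
Reagents that add atoms: sulfuryl chloride, O=S(=O)(Cl)Cl
Why: Electrophilic aromatic chlorination, in which the hydroxyl group directs ortho and para and, with the para and one ortho position blocked by methyl groups, only the second ortho position is open, so a single monochloride should form.

Step 2
Reactants: 2 2-chloro-3,4,6-trimethylphenol
Product: 3 2-chloro-1-methoxy-3,4,6-trimethylbenzene
Conditions: MeI, K2CO3, acetone, reflux
Reagents that add atoms: iodomethane, CI
Why: Williamson ether synthesis, in which K2CO3 readily forms the 2-chloro-6-methylphenoxide and the small MeI still reaches the flanked oxygen; capping the phenol also prevents ipso attack at the para-methyl carbon in the next halogenation.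

Step 3
Reactants: 3 2-chloro-1-methoxy-3,4,6-trimethylbenzene
Product: 4 1-bromo-4-chloro-3-methoxy-2,5,6-trimethylbenzene
Conditions: Br2 (1.05 equiv), FeBr3 (5 mol%), CH2Cl2, 0 °C to rt, dark
Reagents that add atoms: bromine, BrBr
Why: Electrophilic aromatic bromination at the only ring C–H left, which is activated by two ortho methyl groups, while ionic conditions in the dark leave the benzylic positions alone.

Step 4
Reactants: 4 1-bromo-4-chloro-3-methoxy-2,5,6-trimethylbenzene
Product: 7 4-chloro-3-methoxy-2,5,6-trimethylphenol, via aryllithium 5 (not isolated), via lithium aryltrimethoxyborate 6 (not isolated)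
Conditions: n-BuLi, THF, −78 °C; B(OMe)3, −78 °C to rt; then 30% H2O2, aq. NaOH, 0 °C to rt; dilute HCl work-up
Reagents that add atoms: hydrogen peroxide, OO
Why: Bromine–lithium exchange (faster than exchange of the aryl chloride) gives 5, B(OMe)3 traps it as borate 6, and alkaline peroxide moves the aryl group from boron to oxygen (ipso-hydroxylation by boronate oxidation), a sequence that is routine for di-ortho-methyl aryl bromides.

Step 5
Reactants: 7 4-chloro-3-methoxy-2,5,6-trimethylphenol; 8 2,2,6-trimethyl-4H-1,3-dioxin-4-one
Product: 10 4-chloro-3-methoxy-2,5,6-trimethylphenyl 3-oxobutanoate, via acetylketene 9 (not isolated)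
Conditions: 8 (1.5 equiv), xylene, 140 °C, acetone distilled off
Reagents that add atoms: none
Why: Thermal retro-[4+2] fragmentation of 8 releases acetylketene 9, a small and very electrophilic acylating agent that adds even to di-ortho-substituted phenols (acetoacetylation), so the crowded aryl ester bond is made here without any activation of a hindered acid.

Step 6
Reactants: 10 4-chloro-3-methoxy-2,5,6-trimethylphenyl 3-oxobutanoate; 11 malonyl dichloride
Product: 13 4-chloro-3-methoxy-2,5,6-trimethylphenyl 4-hydroxy-6-methyl-2-oxo-2H-pyran-5-carboxylate, via C-acylated acid chloride 12 (not isolated)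
Conditions: 11 (1.3 equiv), CH2Cl2, rt to 40 °C, N2 sweep to remove HCl
Reagents that add atoms: none
Why: Pyrone annulation of a β-keto ester with malonyl dichloride, in which C-acylation of the acetoacetate α-carbon gives 12, the enol oxygen of the acetyl group closes the lactone and tautomerisation gives the 4-hydroxy-2-pyrone; the aryl ring has no free ortho position, so a Pechmann-type coumarin closure is excluded.

Step 7
Reactants: 13 4-chloro-3-methoxy-2,5,6-trimethylphenyl 4-hydroxy-6-methyl-2-oxo-2H-pyran-5-carboxylate
Product: 14 4-chloro-3-methoxy-2,5,6-trimethylphenyl 4-methoxy-6-methyl-2-oxo-2H-pyran-5-carboxylate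
Conditions: Me2SO4, K2CO3, acetone, reflux
Reagents that add atoms: dimethyl sulfate, COS(=O)(=O)OC
Why: O-Alkylation of a vinylogous acid, since 4-hydroxy-2-pyrones react with Me2SO4 and K2CO3 at the 4-oxygen to give 4-methoxy-2-pyrones, and the shielded aryl ester should not be touched by the weak base.

Step 8
Reactants: 14 4-chloro-3-methoxy-2,5,6-trimethylphenyl 4-methoxy-6-methyl-2-oxo-2H-pyran-5-carboxylate; 15 1,1-diethoxyethene
Product: 18 4-chloro-3-methoxy-2,5,6-trimethylphenyl 4-ethoxy-2-methoxy-6-methylbenzoate, via bridged bicyclic lactone 16 (not isolated), via diethoxycyclohexadiene ester 17 (not isolated)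
Conditions: 15 (8 equiv), Et3N (2 mol%), toluene, sealed tube, 130 °C
Reagents that add atoms: none
Why: This is an inverse-electron-demand Diels–Alder reaction of a 2-pyrone-5-carboxylate with a ketene acetal: the electron-rich CH2 terminus of 15 bonds to pyrone C6 of 14 (beta to the aryl ester on pyrone C5 and delta to the lactone carbonyl), the developing negative charge is taken up by the ester and lactone carbonyls, and pyrone C3 closes onto the dialkoxycarbenium carbon in a strongly asynchronous [4+2] that gives bridged lactone 16. Retro-[4+2] loss of CO2 from 16 gives diene 17, and 1,2-elimination of ethanol from its ketal aromatises the ring, so ring A is closed by an intermolecular [4+2] cycloaddition that forms its C5–C6 and C3–C4 bonds. The closest known reaction is the conversion of coumalate esters and other ester-activated 2-pyrones into alkoxybenzoates with 1,1-dialkoxyethenes, here applied to a more hindered and more electron-rich 4-methoxy-6-methyl member of the class. No stereocentre results, because the two bridgehead centres of racemic 16 are destroyed on aromatisation. The step needs regioselectivity (ethoxy para to the ester), which polarity matching should secure: pyrone C6 is the only ring carbon activated by both the ester and the lactone carbonyl, whereas pyrone C3 is the nucleophilic terminus, so the acetal carbon can only end at ring A C4. The aryl ester withdraws more strongly than an alkyl ester and so offsets the donor methoxy group, and its two ortho methyl groups shield the ester carbonyl from the nucleophilic alkene.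

Step 9
Reactants: 18 4-chloro-3-methoxy-2,5,6-trimethylphenyl 4-ethoxy-2-methoxy-6-methylbenzoate
Product: 21 4-chloro-3-methoxy-2,5,6-trimethylphenyl 4-ethoxy-3,5-diformyl-2-methoxy-6-methylbenzoate, via mono(α-chloro ether) 19 (not isolated), via bis(α-chloro ether) 20 (not isolated)
Conditions: Cl2CHOMe (6 equiv), TiCl4 (6 equiv), CH2Cl2, 0 °C to rt; ice-cold 1 M HCl work-up
Reagents that add atoms: dichloromethyl methyl ether, COC(Cl)Cl; water, O
Why: Double Rieche formylation (Friedel–Crafts substitution by the TiCl4-activated α-chloro ether), in which C3 and C5 are the only free positions of ring A and each is ortho or para to both alkoxy groups, the ester is twisted out of conjugation by its two ortho neighbours and ring B has no C–H, and α-chloro ethers 19 and 20 are hydrolysed to the aldehydes on work-up.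

Step 10
Reactants: 21 4-chloro-3-methoxy-2,5,6-trimethylphenyl 4-ethoxy-3,5-diformyl-2-methoxy-6-methylbenzoate
Product: 23 4-chloro-3-methoxy-2,5,6-trimethylphenyl 3,5-diformyl-2,4-dihydroxy-6-methylbenzoate, via bis(dichloroboryl) ether 22 (not isolated)
Conditions: BCl3 (5 equiv, 1 M in CH2Cl2), CH2Cl2, −78 to 0 °C; H2O work-up
Reagents that add atoms: none
Why: Chelation-controlled Lewis acid dealkylation, in which BCl3 is held between a carbonyl oxygen and the neighbouring ether oxygen (the 2-methoxy group of ring A between ester and formyl, the 4-ethoxy group between two formyl groups) and chloride removes the alkyl group, whereas the ring B methoxy group has no carbonyl neighbour and should survive at low temperature; hydrolysis of boron ester 22 releases the two phenols.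

**Compound list**

1 | 2,4,5-trimethylphenol | Oc1cc(C)c(C)cc1C | starting material
2 | 2-chloro-3,4,6-trimethylphenol | Oc1c(Cl)c(C)c(C)cc1C | intermediate
3 | 2-chloro-1-methoxy-3,4,6-trimethylbenzene | COc1c(Cl)c(C)c(C)cc1C | intermediate
4 | 1-bromo-4-chloro-3-methoxy-2,5,6-trimethylbenzene | COc1c(Cl)c(C)c(C)c(Br)c1C | intermediate
5 | (4-chloro-3-methoxy-2,5,6-trimethylphenyl)lithium (not isolated) | [Li]c1c(C)c(OC)c(Cl)c(C)c1C | intermediate
6 | lithium (4-chloro-3-methoxy-2,5,6-trimethylphenyl)trimethoxyborate (not isolated) | [Li+].CO[B-](OC)(OC)c1c(C)c(OC)c(Cl)c(C)c1C | intermediate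
7 | 4-chloro-3-methoxy-2,5,6-trimethylphenol | Oc1c(C)c(OC)c(Cl)c(C)c1C | intermediate
8 | 2,2,6-trimethyl-4H-1,3-dioxin-4-one | CC1=CC(=O)OC(C)(C)O1 | starting material
9 | acetylketene (but-1-ene-1,3-dione; not isolated) | CC(=O)C=C=O | intermediate
10 | 4-chloro-3-methoxy-2,5,6-trimethylphenyl 3-oxobutanoate | CC(=O)CC(=O)Oc1c(C)c(OC)c(Cl)c(C)c1C | intermediate
11 | malonyl dichloride | O=C(Cl)CC(=O)Cl | starting material
12 | 4-chloro-3-methoxy-2,5,6-trimethylphenyl 2-acetyl-5-chloro-3,5-dioxopentanoate (racemic, enolisable; not isolated) | CC(=O)C(C(=O)CC(=O)Cl)C(=O)Oc1c(C)c(OC)c(Cl)c(C)c1C | intermediate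
13 | 4-chloro-3-methoxy-2,5,6-trimethylphenyl 4-hydroxy-6-methyl-2-oxo-2H-pyran-5-carboxylate | CC1=C(C(=O)Oc2c(C)c(OC)c(Cl)c(C)c2C)C(O)=CC(=O)O1 | intermediate
14 | 4-chloro-3-methoxy-2,5,6-trimethylphenyl 4-methoxy-6-methyl-2-oxo-2H-pyran-5-carboxylate | COC1=CC(=O)OC(C)=C1C(=O)Oc1c(C)c(OC)c(Cl)c(C)c1C | intermediate
15 | 1,1-diethoxyethene | C=C(OCC)OCC | starting material
16 | 4-chloro-3-methoxy-2,5,6-trimethylphenyl 8,8-diethoxy-5-methoxy-1-methyl-3-oxo-2-oxabicyclo[2.2.2]oct-5-ene-6-carboxylate (racemic, bridgeheads linked by the bicycle; not isolated) | CCOC1(OCC)CC2(C)OC(=O)C1C(OC)=C2C(=O)Oc1c(C)c(OC)c(Cl)c(C)c1C | intermediate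
17 | 4-chloro-3-methoxy-2,5,6-trimethylphenyl 4,4-diethoxy-6-methoxy-2-methylcyclohexa-1,5-diene-1-carboxylate (not isolated) | CCOC1(OCC)CC(C)=C(C(=O)Oc2c(C)c(OC)c(Cl)c(C)c2C)C(OC)=C1 | intermediate
18 | 4-chloro-3-methoxy-2,5,6-trimethylphenyl 4-ethoxy-2-methoxy-6-methylbenzoate | CCOc1cc(C)c(C(=O)Oc2c(C)c(OC)c(Cl)c(C)c2C)c(OC)c1 | intermediate
19 | 4-chloro-3-methoxy-2,5,6-trimethylphenyl 3-[chloro(methoxy)methyl]-4-ethoxy-6-methoxy-2-methylbenzoate (racemic; not isolated) | CCOc1cc(OC)c(C(=O)Oc2c(C)c(OC)c(Cl)c(C)c2C)c(C)c1C(Cl)OC | intermediate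
20 | 4-chloro-3-methoxy-2,5,6-trimethylphenyl 3,5-bis[chloro(methoxy)methyl]-4-ethoxy-2-methoxy-6-methylbenzoate (mixture of stereoisomers; not isolated) | CCOc1c(C(Cl)OC)c(C)c(C(=O)Oc2c(C)c(OC)c(Cl)c(C)c2C)c(OC)c1C(Cl)OC | intermediate
21 | 4-chloro-3-methoxy-2,5,6-trimethylphenyl 4-ethoxy-3,5-diformyl-2-methoxy-6-methylbenzoate | CCOc1c(C=O)c(C)c(C(=O)Oc2c(C)c(OC)c(Cl)c(C)c2C)c(OC)c1C=O | intermediate
22 | 4-chloro-3-methoxy-2,5,6-trimethylphenyl 2,4-bis[(dichloroboranyl)oxy]-3,5-diformyl-6-methylbenzoate (not isolated) | COc1c(C)c(OC(=O)c2c(C)c(C=O)c(OB(Cl)Cl)c(C=O)c2OB(Cl)Cl)c(C)c(C)c1Cl | intermediate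
23 | 4-chloro-3-methoxy-2,5,6-trimethylphenyl 3,5-diformyl-2,4-dihydroxy-6-methylbenzoate | COc1c(C)c(OC(=O)c2c(C)c(C=O)c(O)c(C=O)c2O)c(C)c(C)c1Cl | target

**Step count**

Total: 10 steps. Longest linear sequence: 10 steps, from 1 to 23; starting materials 8, 11 and 15 enter directly.

**Steps most likely to fail**

Step 8. The cycloaddition may be too slow, because the 4-methoxy donor and the 6-methyl group raise the barrier to attack at pyrone C6; the ketene acetal would then oligomerise or be consumed before it adds across pyrone C3 and C6. The fallback leaves the pyrone and brings ring A in ready-made, setting out from phenol 7 and returning at 18. Commercial methyl 2,4-dihydroxy-6-methylbenzoate (Cc1cc(O)cc(O)c1C(=O)OC) is ethylated at the 4-hydroxyl, the one not hydrogen-bonded to the ester (EtI, K2CO3, acetone), to give methyl 4-ethoxy-2-hydroxy-6-methylbenzoate F1. Methylation (MeI, K2CO3, DMF) gives methyl 4-ethoxy-2-methoxy-6-methylbenzoate F2, and saponification (KOH, aqueous DMSO, 90 °C) gives 4-ethoxy-2-methoxy-6-methylbenzoic acid F3. F3 and 7 are then joined by mixed-anhydride esterification with (CF3CO)2O in toluene, the usual depside coupling for di-ortho-substituted benzoic acids, to give 18.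

Step 9. The second electrophilic substitution may stall, because the first formyl group, held as a TiCl4-bound oxocarbenium ion, deactivates the ring, and the remaining position is flanked on both sides. The fallback sets out from 18 and returns at 23, doing the formylation on a free phenol. BCl3 (1.2 equiv, CH2Cl2, −78 to 0 °C) removes only the ester-chelated methyl group to give 4-chloro-3-methoxy-2,5,6-trimethylphenyl 4-ethoxy-2-hydroxy-6-methylbenzoate F4. A double Duff formylation (hexamethylenetetramine, CF3CO2H, 90 °C, then aqueous HCl) ortho and para to the phenol gives 4-chloro-3-methoxy-2,5,6-trimethylphenyl 4-ethoxy-3,5-diformyl-2-hydroxy-6-methylbenzoate F5. BCl3 then cleaves the ethyl ether between the two formyl groups to give 23.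

Step 6. Self-condensation of malonyl dichloride (through chlorocarbonylketene) may outrun C-acylation of the acetoacetate, and O-acylation may divert material. The fallback sets out from 10 and returns at 13, using a differentiated malonyl unit in two stages. C-Acylation of 10 with methyl 3-chloro-3-oxopropanoate (MgCl2, pyridine, CH2Cl2) gives 1-(4-chloro-3-methoxy-2,5,6-trimethylphenyl) 5-methyl 2-acetyl-3-oxopentanedioate F6. Lactonisation of the acetyl enol onto the methyl ester (DBU, toluene, reflux) gives 13.

**Further compounds**

F1 | step 8 | methyl 4-ethoxy-2-hydroxy-6-methylbenzoate | CCOc1cc(C)c(C(=O)OC)c(O)c1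
F2 | step 8 | methyl 4-ethoxy-2-methoxy-6-methylbenzoate | CCOc1cc(C)c(C(=O)OC)c(OC)c1
F3 | step 8 | 4-ethoxy-2-methoxy-6-methylbenzoic acid | CCOc1cc(C)c(C(=O)O)c(OC)c1
F4 | step 9 | 4-chloro-3-methoxy-2,5,6-trimethylphenyl 4-ethoxy-2-hydroxy-6-methylbenzoate | CCOc1cc(C)c(C(=O)Oc2c(C)c(OC)c(Cl)c(C)c2C)c(O)c1
F5 | step 9 | 4-chloro-3-methoxy-2,5,6-trimethylphenyl 4-ethoxy-3,5-diformyl-2-hydroxy-6-methylbenzoate | CCOc1c(C=O)c(C)c(C(=O)Oc2c(C)c(OC)c(Cl)c(C)c2C)c(O)c1C=O
F6 | step 6 | 1-(4-chloro-3-methoxy-2,5,6-trimethylphenyl) 5-methyl 2-acetyl-3-oxopentanedioate | CC(=O)C(C(=O)CC(=O)OC)C(=O)Oc1c(C)c(OC)c(Cl)c(C)c1C
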